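**Plan**

1. The target is the (2S)-flavanone: ring A is the 7,8-dimethoxybenzo ring, ring C is the pyranone O1–C2–C3–C4–C4a–C8a, and ring B is the 3-hydroxy-4,5-dimethoxyphenyl group on C2. The retrosynthesis cuts, in order, the benzyl ether on ring B, C4–C4a (opening ring C to an aryl bromide carrying a Weinreb amide), C2–O1 (aryl ether), C2–C3 (acetamide aldol) and C–Br on ring A.
2. Enabling feature: C4a is the only free carbon of ring A ortho to O1 (C8 carries OMe), and the acyl carbon C4 is held next to it by the O1–C2–C3 tether. A carbanion at C4a therefore closes ring C by 6-exo attack on C4; the bromine that marks C4a comes from hydroxyl-directed ortho-bromination of 2,3-dimethoxyphenol.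
3. An anionic closure at −100 °C is chosen because an acylium ion would also be attacked by the electron-rich ring B and acid would ionise C2–O1. An aryne across C4a/C8a is polarity-mismatched, since the 8-OMe group would steer the alkoxide to C4a.
4. Forward: rings A and B are bought. The C2–C3 bond is made by aldol addition, the alcohol is oxidised and re-reduced asymmetrically, ring A is attached through O1 by Mitsunobu etherification, ring C is closed at C4–C4a, and the benzyl group is removed last.
5. Stereochemistry: C2 is set as the (R)-carbinol by asymmetric transfer hydrogenation with RuCl[(R,R)-TsDPEN](p-cymene), inverted to (S) in the Mitsunobu step, and not touched afterwards.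

Key step: step 6

**Step 1**
Reactants: 1 2,3-dimethoxyphenol
Product: 2 6-bromo-2,3-dimethoxyphenol
Conditions: NBS (1.0 equiv), i-Pr2NH (10 mol %), CH2Cl2, 0 °C
Reagents that add atoms: N-bromosuccinimide, O=C1CCC(=O)N1Br
Why: Amine-mediated ortho-selective electrophilic bromination of a phenol should deliver bromine to the one free position ortho to the hydroxyl group (C6), which is also para to the 3-methoxy group.

**Step 2**
Reactants: 3 3-(benzyloxy)-4,5-dimethoxybenzaldehyde; 4 N-methoxy-N-methylacetamide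
Product: 6 rac-3-[3-(benzyloxy)-4,5-dimethoxyphenyl]-3-hydroxy-N-methoxy-N-methylpropanamide, via lithium enolate 5 (not isolated)
Conditions: 4, LiN(i-Pr)2, THF, −78 °C; then 3, −78 °C; AcOH
Reagents that add atoms: none
Why: Aldol addition of a lithium amide enolate to a non-enolisable aromatic aldehyde should give the racemic β-hydroxy Weinreb amide, whose stereocentre is erased in the next step.

**Step 3**
Reactants: 6 rac-3-[3-(benzyloxy)-4,5-dimethoxyphenyl]-3-hydroxy-N-methoxy-N-methylpropanamide
Product: 7 3-[3-(benzyloxy)-4,5-dimethoxyphenyl]-N-methoxy-N-methyl-3-oxopropanamide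
Conditions: Dess–Martin periodinane, CH2Cl2, rt
Reagents that add atoms: none
Why: Dess–Martin oxidation of a secondary benzylic alcohol should give the β-keto amide under neutral conditions that leave the N-methoxy amide and the benzyl ether intact.

**Step 4**
Reactants: 7 3-[3-(benzyloxy)-4,5-dimethoxyphenyl]-N-methoxy-N-methyl-3-oxopropanamide
Product: 8 (3R)-3-[3-(benzyloxy)-4,5-dimethoxyphenyl]-3-hydroxy-N-methoxy-N-methylpropanamide
Conditions: RuCl[(R,R)-TsDPEN](p-cymene) (1 mol %), HCO2H/Et3N (5:2), CH2Cl2, 30 °C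
Reagents that add atoms: none
Why: Noyori asymmetric transfer hydrogenation of an aryl ketone, in which the CH–π contact between the cymene ligand and the aryl group in the six-membered hydride-transfer transition state makes the (R,R) catalyst give the (R)-carbinol, as it does with acetophenone and with aryl β-keto amides.

**Step 5**
Reactants: 8 (3R)-3-[3-(benzyloxy)-4,5-dimethoxyphenyl]-3-hydroxy-N-methoxy-N-methylpropanamide; 2 6-bromo-2,3-dimethoxyphenol
Product: 9 (3S)-3-[3-(benzyloxy)-4,5-dimethoxyphenyl]-3-(6-bromo-2,3-dimethoxyphenoxy)-N-methoxy-N-methylpropanamide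
Conditions: PPh3, DIAD, toluene (concentrated), 0 °C to rt
Reagents that add atoms: none
Why: Mitsunobu etherification, in which the phenoxide of 2 displaces the oxyphosphonium group by SN2 with inversion, should turn the (R)-carbinol into the (S)-aryl ether.

**Step 6**
Reactants: 9 (3S)-3-[3-(benzyloxy)-4,5-dimethoxyphenyl]-3-(6-bromo-2,3-dimethoxyphenoxy)-N-methoxy-N-methylpropanamide
Product: 12 (2S)-2-[3-(benzyloxy)-4,5-dimethoxyphenyl]-7,8-dimethoxy-2,3-dihydro-4H-chromen-4-one, via aryllithium 10 (not isolated), via lithium hemiaminal alkoxide 11 (not isolated)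
Conditions: t-BuLi (2.1 equiv), THF, −100 °C, then −78 °C; AcOH, −78 °C
Reagents that add atoms: none
Why: Bromine–lithium exchange at C4a of ring A (the second equivalent of t-BuLi destroys the t-BuBr formed) should give aryllithium 10, which adds to the tethered Weinreb amide carbonyl to form C4–C4a and the chelated lithium hemiaminal 11; acetic acid at −78 °C then releases the ketone and N,O-dimethylhydroxylamine. The closest known reaction type is the Parham cyclisation (cycloacylation) of ortho-bromoaryl ethers carrying an internal amide or carboxylate, an established way to chroman-4-ones. Ring C closes in the 6-exo-trig mode. No lasting stereocentre is formed, because the hemiaminal carbon of 11 is lost on collapse, and C2 is not involved, so its (S) configuration should carry through. The step needs site selectivity for C4a over the equally electron-rich ring B, which the C–Br bond fixes, and chemoselectivity against deprotonation next to the amide with β-elimination of the phenoxide and against base-induced opening of ring C; the fast exchange at −100 °C, the immediate intramolecular trapping and the survival of the N-methoxy chelate until the acidic quench should secure this.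

**Step 7**
Reactants: 12 (2S)-2-[3-(benzyloxy)-4,5-dimethoxyphenyl]-7,8-dimethoxy-2,3-dihydro-4H-chromen-4-one
Product: 13 (2S)-2-(3-hydroxy-4,5-dimethoxyphenyl)-7,8-dimethoxy-2,3-dihydro-4H-chromen-4-one
Conditions: H2 (1 atm), Pd/C (10 wt %), EtOAc, rt
Reagents that add atoms: none
Why: Catalytic hydrogenolysis of the aryl benzyl ether under neutral conditions should free the ring B phenol faster than the cyclic benzylic C2–O1 bond is cleaved or the aryl ketone reduced, and without base ring C cannot open, so the (S) centre is kept.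

**Compound list**

1 | 2,3-dimethoxyphenol | COc1cccc(O)c1OC | starting material
2 | 6-bromo-2,3-dimethoxyphenol | COc1ccc(Br)c(O)c1OC | intermediate
3 | 3-(benzyloxy)-4,5-dimethoxybenzaldehyde | O=Cc1cc(OC)c(OC)c(OCc2ccccc2)c1 | starting material
4 | N-methoxy-N-methylacetamide | CC(=O)N(C)OC | starting material
5 | lithium 1-[methoxy(methyl)amino]ethen-1-olate (lithium enolate of 4) | [Li]OC(=C)N(C)OC | intermediate (not isolated)
6 | rac-3-[3-(benzyloxy)-4,5-dimethoxyphenyl]-3-hydroxy-N-methoxy-N-methylpropanamide | CON(C)C(=O)CC(O)c1cc(OC)c(OC)c(OCc2ccccc2)c1 | intermediate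
7 | 3-[3-(benzyloxy)-4,5-dimethoxyphenyl]-N-methoxy-N-methyl-3-oxopropanamide | CON(C)C(=O)CC(=O)c1cc(OC)c(OC)c(OCc2ccccc2)c1 | intermediate
8 | (3R)-3-[3-(benzyloxy)-4,5-dimethoxyphenyl]-3-hydroxy-N-methoxy-N-methylpropanamide | CON(C)C(=O)C[C@@H](O)c1cc(OC)c(OC)c(OCc2ccccc2)c1 | intermediate
9 | (3S)-3-[3-(benzyloxy)-4,5-dimethoxyphenyl]-3-(6-bromo-2,3-dimethoxyphenoxy)-N-methoxy-N-methylpropanamide | CON(C)C(=O)C[C@H](Oc1c(Br)ccc(OC)c1OC)c1cc(OC)c(OC)c(OCc2ccccc2)c1 | intermediate
10 | {2-[(1S)-1-[3-(benzyloxy)-4,5-dimethoxyphenyl]-3-[methoxy(methyl)amino]-3-oxopropoxy]-3,4-dimethoxyphenyl}lithium | CON(C)C(=O)C[C@H](Oc1c([Li])ccc(OC)c1OC)c1cc(OC)c(OC)c(OCc2ccccc2)c1 | intermediate (not isolated)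
11 | lithium (2S)-2-[3-(benzyloxy)-4,5-dimethoxyphenyl]-7,8-dimethoxy-4-[methoxy(methyl)amino]-3,4-dihydro-2H-chromen-4-olate (C4 configuration undefined) | COc1cc([C@@H]2CC(O[Li])(N(C)OC)c3ccc(OC)c(OC)c3O2)cc(OCc2ccccc2)c1OC | intermediate (not isolated)
12 | (2S)-2-[3-(benzyloxy)-4,5-dimethoxyphenyl]-7,8-dimethoxy-2,3-dihydro-4H-chromen-4-one | COc1cc([C@@H]2CC(=O)c3ccc(OC)c(OC)c3O2)cc(OCc2ccccc2)c1OC | intermediate
13 | (2S)-2-(3-hydroxy-4,5-dimethoxyphenyl)-7,8-dimethoxy-2,3-dihydro-4H-chromen-4-one | COc1cc([C@@H]2CC(=O)c3ccc(OC)c(OC)c3O2)cc(O)c1OC | target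

**Step count and risks**

Total steps: 7. Longest linear sequence: 6 (steps 2 to 7, from aldehyde 3); step 1 supplies the phenol that joins in step 5.

Steps most likely to fail:

Step 5 (Mitsunobu etherification). The activated alcohol may eliminate to the cinnamamide, the electron-rich benzylic oxyphosphonium may ionise and erode the enantiopurity, and the doubly ortho-substituted phenol may attack slowly. The fallback makes the C2–O1 bond by iridium-catalysed enantioselective allylic etherification instead. It sets out from aldehyde 3 and bromophenol 2 and comes back at 9.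
- Olefination of 3 with triethyl phosphonoacetate (LiCl, DBU, MeCN) would give ethyl (2E)-3-[3-(benzyloxy)-4,5-dimethoxyphenyl]prop-2-enoate F1.
- i-Bu2AlH (CH2Cl2, −78 °C) would give (2E)-3-[3-(benzyloxy)-4,5-dimethoxyphenyl]prop-2-en-1-ol F2.
- ClCO2Me/pyridine would give (2E)-3-[3-(benzyloxy)-4,5-dimethoxyphenyl]prop-2-en-1-yl methyl carbonate F3.
- F3 and phenol 2 (deprotonated in the flask with LiN(SiMe3)2) with [Ir(cod)Cl]2 and a BINOL-derived phosphoramidite ligand, in the enantiomer that gives the (S)-ether, would give the branched ether 1-bromo-2-{[(1S)-1-[3-(benzyloxy)-4,5-dimethoxyphenyl]prop-2-en-1-yl]oxy}-3,4-dimethoxybenzene F4.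
- Hydroboration with 9-BBN and oxidation with NaBO3·4H2O would give (3S)-3-[3-(benzyloxy)-4,5-dimethoxyphenyl]-3-(6-bromo-2,3-dimethoxyphenoxy)propan-1-ol F5.
- TEMPO/PhI(OAc)2 in MeCN–water would give (3S)-3-[3-(benzyloxy)-4,5-dimethoxyphenyl]-3-(6-bromo-2,3-dimethoxyphenoxy)propanoic acid F6.
- Coupling with N,O-dimethylhydroxylamine hydrochloride (EDC·HCl, HOBt, i-Pr2NEt) would return to 9.

Step 6 (lithiation and cycloacylation). The alkyllithium or the aryllithium may deprotonate next to the amide and expel the phenoxide by β-elimination, the aryllithium may be protonated before it cyclises, or the alkyllithium may attack the amide. The fallback closes ring C by electrophilic cycloacylation of a bromine-free acid. It sets out from 8 and phenol 1 and comes back at 12.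
- Mitsunobu coupling as in step 5 would give (3S)-3-[3-(benzyloxy)-4,5-dimethoxyphenyl]-3-(2,3-dimethoxyphenoxy)-N-methoxy-N-methylpropanamide F7.
- i-Bu2AlH (THF, −78 °C) would give (3S)-3-[3-(benzyloxy)-4,5-dimethoxyphenyl]-3-(2,3-dimethoxyphenoxy)propanal F8.
- Pinnick oxidation (NaClO2, NaH2PO4, 2-methyl-2-butene, t-BuOH–water) would give (3S)-3-[3-(benzyloxy)-4,5-dimethoxyphenyl]-3-(2,3-dimethoxyphenoxy)propanoic acid F9.
- (COCl)2 with catalytic DMF would give (3S)-3-[3-(benzyloxy)-4,5-dimethoxyphenyl]-3-(2,3-dimethoxyphenoxy)propanoyl chloride F10.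
- F10 would be treated without isolation with SnCl4 (CH2Cl2, −78 °C). Friedel–Crafts acylation at the only position of the phenoxy ring ortho to the ether oxygen, which is para to a methoxy group, should then give 12.

Step 1 (bromination). Bromination may occur para to the hydroxyl group or twice. The fallback places the bromine by directed ortho-metalation. It sets out from 1 and comes back at 2.
- MOMCl/i-Pr2NEt would give 1,2-dimethoxy-3-(methoxymethoxy)benzene F11.
- Lithiation next to the methoxymethoxy group with n-BuLi (THF, 0 °C) and quenching with 1,2-dibromotetrachloroethane would give 1-bromo-3,4-dimethoxy-2-(methoxymethoxy)benzene F12.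
- HCl in MeOH would return to 2.

**Further compounds**

F1 | step 5 | ethyl (2E)-3-[3-(benzyloxy)-4,5-dimethoxyphenyl]prop-2-enoate | CCOC(=O)/C=C/c1cc(OC)c(OC)c(OCc2ccccc2)c1
F2 | step 5 | (2E)-3-[3-(benzyloxy)-4,5-dimethoxyphenyl]prop-2-en-1-ol | OC/C=C/c1cc(OC)c(OC)c(OCc2ccccc2)c1
F3 | step 5 | (2E)-3-[3-(benzyloxy)-4,5-dimethoxyphenyl]prop-2-en-1-yl methyl carbonate | COC(=O)OC/C=C/c1cc(OC)c(OC)c(OCc2ccccc2)c1
F4 | step 5 | 1-bromo-2-{[(1S)-1-[3-(benzyloxy)-4,5-dimethoxyphenyl]prop-2-en-1-yl]oxy}-3,4-dimethoxybenzene | C=C[C@H](Oc1c(Br)ccc(OC)c1OC)c1cc(OC)c(OC)c(OCc2ccccc2)c1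
F5 | step 5 | (3S)-3-[3-(benzyloxy)-4,5-dimethoxyphenyl]-3-(6-bromo-2,3-dimethoxyphenoxy)propan-1-ol | OCC[C@H](Oc1c(Br)ccc(OC)c1OC)c1cc(OC)c(OC)c(OCc2ccccc2)c1
F6 | step 5 | (3S)-3-[3-(benzyloxy)-4,5-dimethoxyphenyl]-3-(6-bromo-2,3-dimethoxyphenoxy)propanoic acid | OC(=O)C[C@H](Oc1c(Br)ccc(OC)c1OC)c1cc(OC)c(OC)c(OCc2ccccc2)c1
F7 | step 6 | (3S)-3-[3-(benzyloxy)-4,5-dimethoxyphenyl]-3-(2,3-dimethoxyphenoxy)-N-methoxy-N-methylpropanamide | CON(C)C(=O)C[C@H](Oc1cccc(OC)c1OC)c1cc(OC)c(OC)c(OCc2ccccc2)c1
F8 | step 6 | (3S)-3-[3-(benzyloxy)-4,5-dimethoxyphenyl]-3-(2,3-dimethoxyphenoxy)propanal | O=CC[C@H](Oc1cccc(OC)c1OC)c1cc(OC)c(OC)c(OCc2ccccc2)c1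
F9 | step 6 | (3S)-3-[3-(benzyloxy)-4,5-dimethoxyphenyl]-3-(2,3-dimethoxyphenoxy)propanoic acid | OC(=O)C[C@H](Oc1cccc(OC)c1OC)c1cc(OC)c(OC)c(OCc2ccccc2)c1
F10 | step 6 | (3S)-3-[3-(benzyloxy)-4,5-dimethoxyphenyl]-3-(2,3-dimethoxyphenoxy)propanoyl chloride | ClC(=O)C[C@H](Oc1cccc(OC)c1OC)c1cc(OC)c(OC)c(OCc2ccccc2)c1
F11 | step 1 | 1,2-dimethoxy-3-(methoxymethoxy)benzene | COCOc1cccc(OC)c1OC
F12 | step 1 | 1-bromo-3,4-dimethoxy-2-(methoxymethoxy)benzene | COCOc1c(Br)ccc(OC)c1OC
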